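**Retrosynthetic overview**
- The target (34) ⇐ silyl ether cleavage, side-chain cross-metathesis and Mitsunobu esterification with inversion at C2 ⇐ anti epoxy alcohol 29 ⇐ hydroxyl-directed epoxidation of the 11-membered trienol 28 (oxirane formed second).
- The 11-membered carbocycle (formed first) ⇐ C10–C11 C(sp3)–C(sp2) bond, closed by a nickel-electrocatalysed decarboxylative alkenylation inside seco acid 23 (vinyl iodide plus redox-active ester).
- 23 ⇐ E-selective Wittig olefination (C7=C8) with ylide 20 ⇐ Johnson–Claisen ester 17 (C5 quaternary centre by 1,3-chirality transfer from the temporary C3 carbinol).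
- 17 ⇐ chelation-controlled alkenyl addition of 12 to the α-(PMB-oxy) aldehyde 9 ⇐ vinyl iodide 5 (alkyne carboalumination) ⇐ methyl (S)-glycerate acetonide 1, the only source of chirality.

Assumption: C-locants in the Why lines are those of the target's 12-oxabicyclo[9.1.0]dodecane name (C1 epoxide C–Me, C2 ester carbinol, C5 quaternary carbon, C8 carbon bearing CH2OH, C11 epoxide CH), and a two-stage one-pot operation counts as one step.

Step 1
Reactants: 1 methyl (S)-2,2-dimethyl-1,3-dioxolane-4-carboxylate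
Product: 3 (R)-4-ethynyl-2,2-dimethyl-1,3-dioxolane, via (S)-glyceraldehyde acetonide 2 (not isolated)
Conditions: i-Bu2AlH, CH2Cl2, −78 °C; then MeOH, K2CO3, dimethyl (1-diazo-2-oxopropyl)phosphonate, −78 °C → rt
Reagents that add atoms: dimethyl (1-diazo-2-oxopropyl)phosphonate (Ohira–Bestmann reagent), COP(=O)(OC)C(=[N+]=[N-])C(C)=O
Why: One-pot ester half-reduction and Seyferth–Gilbert homologation (Ohira–Bestmann variant) gives the terminal alkyne, and the bought α-alkoxy stereocentre (future C2) is not touched under the mild K2CO3/MeOH conditions.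

Step 2
Reactants: 3 (R)-4-ethynyl-2,2-dimethyl-1,3-dioxolane
Product: 5 (R)-4-[(E)-1-iodoprop-1-en-2-yl]-2,2-dimethyl-1,3-dioxolane, via alkenylalane 4 (not isolated)
Conditions: AlMe3 (3 equiv), Cp2ZrCl2 (20 mol %), H2O (1 equiv), CH2Cl2, −20 °C; then I2, THF, −20 → 0 °C
Reagents that add atoms: trimethylaluminium, C[Al](C)C; iodine, II
Why: Zirconium-catalysed Negishi carboalumination adds Me and Al syn with Me on the internal carbon, and iodinolysis with retention fixes the E geometry of the future C1=C11 alkene; the water-accelerated protocol at −20 °C spares the acetonide.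

Step 3
Reactants: 5 (R)-4-[(E)-1-iodoprop-1-en-2-yl]-2,2-dimethyl-1,3-dioxolane
Product: 7 (4R)-4-[(E)-1-iodoprop-1-en-2-yl]-2-(4-methoxyphenyl)-1,3-dioxolane, via diol 6 (not isolated)
Conditions: PPTS, MeOH, 45 °C; evaporate; then 4-MeOC6H4CH(OMe)2, PPTS, CH2Cl2, rt
Reagents that add atoms: 4-methoxybenzaldehyde dimethyl acetal, COC(OC)c1ccc(OC)cc1
Why: Acid-catalysed transacetalisation swaps the acetonide for a 4-methoxybenzylidene acetal (both acetal epimers, the new centre is destroyed in step 4) without touching the C2 stereocentre or the vinyl iodide.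

Step 4
Reactants: 7 (4R)-4-[(E)-1-iodoprop-1-en-2-yl]-2-(4-methoxyphenyl)-1,3-dioxolane
Product: 8 (R,E)-4-iodo-2-[(4-methoxybenzyl)oxy]-3-methylbut-3-en-1-ol
Conditions: i-Bu2AlH (3 equiv), CH2Cl2, −78 → 0 °C
Reagents that add atoms: none
Why: Regioselective reductive acetal opening: aluminium binds the less hindered primary oxygen and hydride is delivered to the oxocarbenium ion, leaving the PMB ether on the secondary (C2) oxygen and a free primary alcohol.

Step 5
Reactants: 8 (R,E)-4-iodo-2-[(4-methoxybenzyl)oxy]-3-methylbut-3-en-1-ol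
Product: 9 (R,E)-4-iodo-2-[(4-methoxybenzyl)oxy]-3-methylbut-3-enal
Conditions: Dess–Martin periodinane, NaHCO3, CH2Cl2, 0 °C; used crude at once
Reagents that add atoms: none
Why: Buffered Dess–Martin oxidation gives the α-alkoxy aldehyde under near-neutral conditions, which limits epimerisation of the α-alkoxy, β,γ-unsaturated centre.

Step 6
Reactants: 10 pent-1-en-4-yne
Product: 12 (E)-1-iodo-2-methylpenta-1,4-diene, via alkenylalane 11 (not isolated)
Conditions: AlMe3 (2 equiv), Cp2ZrCl2 (25 mol %), CH2Cl2, 0 °C → rt; then I2, THF, −30 °C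
Reagents that add atoms: trimethylaluminium, C[Al](C)C; iodine, II
Why: Negishi carboalumination–iodination of the terminal alkyne gives the E vinyl iodide (I cis to Me), which fixes the olefin geometry that the Claisen step later translates into the C5 configuration.

Step 7
Reactants: 9 (R,E)-4-iodo-2-[(4-methoxybenzyl)oxy]-3-methylbut-3-enal; 12 (E)-1-iodo-2-methylpenta-1,4-diene
Product: 15 (1E,3R,4R,5E)-1-iodo-3-[(4-methoxybenzyl)oxy]-2,6-dimethylnona-1,5,8-trien-4-ol, via alkenyllithium 13 (not isolated), via alkenylmagnesium bromide 14 (not isolated)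
Conditions: 12, t-BuLi (2.05 equiv), Et2O, −78 °C; MgBr2·OEt2, −78 → 0 °C; then 9 precomplexed with MgBr2·OEt2, CH2Cl2, −78 °C; aq NH4Cl
Reagents that add atoms: none
Why: Cram-chelate addition: magnesium bridges the aldehyde and PMB-ether oxygens and the alkenyl Grignard attacks from the face bearing the small α-hydrogen, giving the syn (3R,4R) alcohol, so the temporary C3 carbinol is controlled by the bought C2 centre.

Step 8
Reactants: 15 (1E,3R,4R,5E)-1-iodo-3-[(4-methoxybenzyl)oxy]-2,6-dimethylnona-1,5,8-trien-4-ol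
Product: 17 ethyl (3S,4E,6S,7E)-8-iodo-6-[(4-methoxybenzyl)oxy]-3,7-dimethyl-3-(prop-2-en-1-yl)octa-4,7-dienoate, via ketene acetal 16 (not isolated)
Conditions: MeC(OEt)3 (10 equiv), EtCO2H (10 mol %), xylene, 135 °C, EtOH distilled off
Reagents that add atoms: triethyl orthoacetate, CCOC(C)(OCC)OCC
Why: Johnson–Claisen rearrangement through a chair transition state with the carbinol substituent equatorial (enforced by the cis methyl) is suprafacial, so the carbinol chirality is transferred to the new C5 quaternary centre (S) and the C3=C4 alkene is formed E; the PMB ether and vinyl iodide are thermally inert.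

Step 9
Reactants: 18 ethyl (triphenyl-λ5-phosphanylidene)acetate; 19 methyl acrylate
Product: 20 1-ethyl 5-methyl 2-(triphenyl-λ5-phosphanylidene)pentanedioate
Conditions: toluene, 80 °C
Reagents that add atoms: none
Why: Michael addition of the stabilised ylide to the acrylate followed by proton transfer regenerates a stabilised, α-substituted ylide.

Step 10
Reactants: 17 ethyl (3S,4E,6S,7E)-8-iodo-6-[(4-methoxybenzyl)oxy]-3,7-dimethyl-3-(prop-2-en-1-yl)octa-4,7-dienoate; 20 1-ethyl 5-methyl 2-(triphenyl-λ5-phosphanylidene)pentanedioate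
Product: 22 methyl (4E,7S,8E,10S,11E)-4-(ethoxycarbonyl)-12-iodo-10-[(4-methoxybenzyl)oxy]-7,11-dimethyl-7-(prop-2-en-1-yl)dodeca-4,8,11-trienoate, via aldehyde 21 (not isolated)
Conditions: i-Bu2AlH (1.1 equiv), toluene, −78 °C; MeOH; then 20, −78 → 90 °C
Reagents that add atoms: none
Why: Half-reduction to the aldehyde and Wittig olefination with the α-substituted stabilised ylide gives the trisubstituted enoate with CO2Et trans to C6, which is the C7=C8 geometry of the target (C6 and C9 cis).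

Step 11
Reactants: 22 methyl (4E,7S,8E,10S,11E)-4-(ethoxycarbonyl)-12-iodo-10-[(4-methoxybenzyl)oxy]-7,11-dimethyl-7-(prop-2-en-1-yl)dodeca-4,8,11-trienoate
Product: 23 (4E,7S,8E,10S,11E)-4-(ethoxycarbonyl)-12-iodo-10-[(4-methoxybenzyl)oxy]-7,11-dimethyl-7-(prop-2-en-1-yl)dodeca-4,8,11-trienoic acid
Conditions: LiOH·H2O (1.2 equiv), THF/H2O, 0 °C; then 1 M HCl
Reagents that add atoms: lithium hydroxide, [Li+].[OH-]
Why: Chemoselective saponification: the unhindered saturated methyl ester is hydrolysed much faster than the α-branched conjugated ethyl ester, and the vinyl iodide and PMB ether are base-stable.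

Step 12
Reactants: 23 (4E,7S,8E,10S,11E)-4-(ethoxycarbonyl)-12-iodo-10-[(4-methoxybenzyl)oxy]-7,11-dimethyl-7-(prop-2-en-1-yl)dodeca-4,8,11-trienoic acid
Product: 25 ethyl (1E,4S,5E,7S,8E)-7-[(4-methoxybenzyl)oxy]-4,8-dimethyl-4-(prop-2-en-1-yl)cycloundeca-1,5,8-triene-1-carboxylate, via N-acyloxyphthalimide 24 (not isolated)
Conditions: N-hydroxyphthalimide, N,N′-diisopropylcarbodiimide, DMAP (5 mol %), CH2Cl2, rt; solvent switched to DMF; then slow addition (12 h, final 2 mM) to NiCl2(dme) (20 mol %), 2,2′-bipyridine (24 mol %), AgNO3 (0.3 equiv), LiCl (0.1 M), DMF, Mg anode, reticulated vitreous carbon cathode, undivided cell, constant current 3 mA, rt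
Reagents that add atoms: none
Why: Proposed new method: cathodically generated zerovalent nickel–bipyridine inserts into the C11–I bond with retention of the E geometry, reduction of the N-acyloxyphthalimide (by monovalent nickel or at the silver-modified cathode) releases CO2 and phthalimide anion to give a primary C10 radical, the tethered divalent alkenylnickel captures it and reductive elimination from trivalent nickel forms the C10–C11 bond and the 11-membered ring, with high dilution and slow addition favouring ring closure over oligomers and no stereocentre touched; the closest known reaction is the intermolecular nickel-electrocatalysed decarboxylative alkenylation of redox-active esters with alkenyl iodides used to build 1,5-diene terpenoid chains, which has not been run as a macrocyclisation.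

Step 13
Reactants: 25 ethyl (1E,4S,5E,7S,8E)-7-[(4-methoxybenzyl)oxy]-4,8-dimethyl-4-(prop-2-en-1-yl)cycloundeca-1,5,8-triene-1-carboxylate
Product: 26 [(1E,4S,5E,7S,8E)-7-[(4-methoxybenzyl)oxy]-4,8-dimethyl-4-(prop-2-en-1-yl)cycloundeca-1,5,8-trien-1-yl]methanol
Conditions: i-Bu2AlH (2.5 equiv), CH2Cl2, −78 °C
Reagents that add atoms: none
Why: 1,2-Reduction of the conjugated ester gives the C8 hydroxymethyl group without changing the olefin geometry; the ether and the other alkenes are inert to the hydride.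

Step 14
Reactants: 26 [(1E,4S,5E,7S,8E)-7-[(4-methoxybenzyl)oxy]-4,8-dimethyl-4-(prop-2-en-1-yl)cycloundeca-1,5,8-trien-1-yl]methanol
Product: 27 tert-butyl{[(1E,4S,5E,7S,8E)-7-[(4-methoxybenzyl)oxy]-4,8-dimethyl-4-(prop-2-en-1-yl)cycloundeca-1,5,8-trien-1-yl]methoxy}dimethylsilane
Conditions: TBSCl, imidazole, CH2Cl2, 0 °C → rt
Reagents that add atoms: tert-butyldimethylsilyl chloride, CC(C)(C)[Si](C)(C)Cl
Why: Silylation masks the primary allylic alcohol so that it can neither direct epoxidation of C7=C8 nor be acylated in the Mitsunobu step.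

Step 15
Reactants: 27 tert-butyl{[(1E,4S,5E,7S,8E)-7-[(4-methoxybenzyl)oxy]-4,8-dimethyl-4-(prop-2-en-1-yl)cycloundeca-1,5,8-trien-1-yl]methoxy}dimethylsilane
Product: 28 (1S,2E,6E,9S,10E)-6-{[(tert-butyldimethylsilyl)oxy]methyl}-2,9-dimethyl-9-(prop-2-en-1-yl)cycloundeca-2,6,10-trien-1-ol
Conditions: DDQ (1.2 equiv), CH2Cl2/pH 7 buffer, 0 °C
Reagents that add atoms: none
Why: Oxidative PMB ether cleavage (hydride abstraction, hemiacetal hydrolysis) frees the C2 hydroxyl with its configuration unchanged; low temperature and buffer keep the silyl ether and limit over-oxidation of the bis-allylic alcohol.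

Step 16
Reactants: 28 (1S,2E,6E,9S,10E)-6-{[(tert-butyldimethylsilyl)oxy]methyl}-2,9-dimethyl-9-(prop-2-en-1-yl)cycloundeca-2,6,10-trien-1-ol
Product: 29 (1S,2S,3E,5S,7E,11S)-8-{[(tert-butyldimethylsilyl)oxy]methyl}-1,5-dimethyl-5-(prop-2-en-1-yl)-12-oxabicyclo[9.1.0]dodeca-3,7-dien-2-ol
Conditions: VO(acac)2 (5 mol %), t-BuOOH (1.5 equiv), CH2Cl2, 0 °C
Reagents that add atoms: tert-butyl hydroperoxide, CC(C)(C)OO
Why: Vanadium-catalysed hydroxyl-directed epoxidation: the vanadate ester of the C2 hydroxyl delivers oxygen to the electron-rich trisubstituted C1=C11 alkene in the A(1,2)-minimised conformer (C2–H near the C1 methyl), giving the anti (erythro) epoxy alcohol and so setting C1 and C11 from C2, while the silyl-ether-flanked C7=C8, the hindered C3=C4 and the allyl group do not react.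

Step 17
Reactants: 29 (1S,2S,3E,5S,7E,11S)-8-{[(tert-butyldimethylsilyl)oxy]methyl}-1,5-dimethyl-5-(prop-2-en-1-yl)-12-oxabicyclo[9.1.0]dodeca-3,7-dien-2-ol; 30 3-methylbut-2-enoic acid
Product: 31 (1R,2R,3E,5S,7E,11S)-8-{[(tert-butyldimethylsilyl)oxy]methyl}-1,5-dimethyl-5-(prop-2-en-1-yl)-12-oxabicyclo[9.1.0]dodeca-3,7-dien-2-yl 3-methylbut-2-enoate
Conditions: PPh3, DIAD, toluene, 0 °C → rt
Reagents that add atoms: none
Why: Mitsunobu esterification: the C2 hydroxyl is activated as an alkoxyphosphonium ion and displaced by the carboxylate in an SN2 step with inversion (2S → 2R), which converts the anti epoxy alcohol into the syn (threo) ester of the target and installs the senecioate in the same operation.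

Step 18
Reactants: 31 (1R,2R,3E,5S,7E,11S)-8-{[(tert-butyldimethylsilyl)oxy]methyl}-1,5-dimethyl-5-(prop-2-en-1-yl)-12-oxabicyclo[9.1.0]dodeca-3,7-dien-2-yl 3-methylbut-2-enoate; 32 2-methylbut-3-en-2-ol
Product: 33 (1R,2R,3E,5S,7E,11S)-8-{[(tert-butyldimethylsilyl)oxy]methyl}-5-[(2E)-4-hydroxy-4-methylpent-2-en-1-yl]-1,5-dimethyl-12-oxabicyclo[9.1.0]dodeca-3,7-dien-2-yl 3-methylbut-2-enoate
Conditions: 32 (10 equiv), second-generation Grubbs catalyst RuCl2(H2IMes)(PCy3)(=CHPh) (5 mol %), CH2Cl2, 40 °C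
Reagents that add atoms: none
Why: Olefin cross-metathesis of the only terminal alkene with the tertiary allylic alcohol gives the E side-chain olefin; the trisubstituted, neopentyl-flanked and conjugated alkenes and the epoxide are unreactive toward the ruthenium carbene.

Step 19
Reactants: 33 (1R,2R,3E,5S,7E,11S)-8-{[(tert-butyldimethylsilyl)oxy]methyl}-5-[(2E)-4-hydroxy-4-methylpent-2-en-1-yl]-1,5-dimethyl-12-oxabicyclo[9.1.0]dodeca-3,7-dien-2-yl 3-methylbut-2-enoate
Product: 34 target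
Conditions: HF·pyridine, pyridine, THF, 0 °C
Reagents that add atoms: none
Why: Buffered fluoride desilylation frees the primary allylic alcohol without opening the epoxide, cleaving the ester or ionising the tertiary allylic alcohol.

**Compound list**
1 | methyl (S)-2,2-dimethyl-1,3-dioxolane-4-carboxylate | COC(=O)[C@@H]1COC(C)(C)O1 | starting material
2 | (S)-2,2-dimethyl-1,3-dioxolane-4-carbaldehyde | O=C[C@@H]1COC(C)(C)O1 | intermediate (not isolated)
3 | (R)-4-ethynyl-2,2-dimethyl-1,3-dioxolane | C#C[C@@H]1COC(C)(C)O1 | intermediate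
4 | {(E)-2-[(4R)-2,2-dimethyl-1,3-dioxolan-4-yl]prop-1-en-1-yl}dimethylalumane | C[Al](C)/C=C(\C)[C@@H]1COC(C)(C)O1 | intermediate (not isolated)
5 | (R)-4-[(E)-1-iodoprop-1-en-2-yl]-2,2-dimethyl-1,3-dioxolane | I/C=C(\C)[C@@H]1COC(C)(C)O1 | intermediate
6 | (R,E)-4-iodo-3-methylbut-3-ene-1,2-diol | I/C=C(\C)[C@@H](O)CO | intermediate (not isolated)
7 | (4R)-4-[(E)-1-iodoprop-1-en-2-yl]-2-(4-methoxyphenyl)-1,3-dioxolane (both acetal epimers) | I/C=C(\C)[C@@H]1COC(c2ccc(OC)cc2)O1 | intermediate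
8 | (R,E)-4-iodo-2-[(4-methoxybenzyl)oxy]-3-methylbut-3-en-1-ol | I/C=C(\C)[C@H](CO)OCc1ccc(OC)cc1 | intermediate
9 | (R,E)-4-iodo-2-[(4-methoxybenzyl)oxy]-3-methylbut-3-enal | I/C=C(\C)[C@H](C=O)OCc1ccc(OC)cc1 | intermediate
10 | pent-1-en-4-yne | C=CCC#C | starting material
11 | dimethyl[(E)-2-methylpenta-1,4-dien-1-yl]alumane | C[Al](C)/C=C(\C)CC=C | intermediate (not isolated)
12 | (E)-1-iodo-2-methylpenta-1,4-diene | I/C=C(\C)CC=C | intermediate
13 | [(E)-2-methylpenta-1,4-dien-1-yl]lithium | [Li]/C=C(\C)CC=C | intermediate (not isolated)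
14 | [(E)-2-methylpenta-1,4-dien-1-yl]magnesium bromide | Br[Mg]/C=C(\C)CC=C | intermediate (not isolated)
15 | (1E,3R,4R,5E)-1-iodo-3-[(4-methoxybenzyl)oxy]-2,6-dimethylnona-1,5,8-trien-4-ol | I/C=C(\C)[C@H]([C@H](O)/C=C(\C)CC=C)OCc1ccc(OC)cc1 | intermediate
16 | (1E,3R,4R,5E)-4-[(1-ethoxyethenyl)oxy]-1-iodo-3-[(4-methoxybenzyl)oxy]-2,6-dimethylnona-1,5,8-triene (ketene acetal) | I/C=C(\C)[C@H]([C@H](OC(=C)OCC)/C=C(\C)CC=C)OCc1ccc(OC)cc1 | intermediate (not isolated)
17 | ethyl (3S,4E,6S,7E)-8-iodo-6-[(4-methoxybenzyl)oxy]-3,7-dimethyl-3-(prop-2-en-1-yl)octa-4,7-dienoate | I/C=C(\C)[C@H](/C=C/[C@@](C)(CC=C)CC(=O)OCC)OCc1ccc(OC)cc1 | intermediate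
18 | ethyl (triphenyl-λ5-phosphanylidene)acetate | CCOC(=O)C=P(c1ccccc1)(c1ccccc1)c1ccccc1 | starting material
19 | methyl acrylate | C=CC(=O)OC | starting material
20 | 1-ethyl 5-methyl 2-(triphenyl-λ5-phosphanylidene)pentanedioate | CCOC(=O)C(CCC(=O)OC)=P(c1ccccc1)(c1ccccc1)c1ccccc1 | intermediate
21 | (3S,4E,6S,7E)-8-iodo-6-[(4-methoxybenzyl)oxy]-3,7-dimethyl-3-(prop-2-en-1-yl)octa-4,7-dienal | I/C=C(\C)[C@H](/C=C/[C@@](C)(CC=C)CC=O)OCc1ccc(OC)cc1 | intermediate (not isolated)
22 | methyl (4E,7S,8E,10S,11E)-4-(ethoxycarbonyl)-12-iodo-10-[(4-methoxybenzyl)oxy]-7,11-dimethyl-7-(prop-2-en-1-yl)dodeca-4,8,11-trienoate | I/C=C(\C)[C@H](/C=C/[C@@](C)(CC=C)C/C=C(\CCC(=O)OC)C(=O)OCC)OCc1ccc(OC)cc1 | intermediate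
23 | (4E,7S,8E,10S,11E)-4-(ethoxycarbonyl)-12-iodo-10-[(4-methoxybenzyl)oxy]-7,11-dimethyl-7-(prop-2-en-1-yl)dodeca-4,8,11-trienoic acid | I/C=C(\C)[C@H](/C=C/[C@@](C)(CC=C)C/C=C(\CCC(=O)O)C(=O)OCC)OCc1ccc(OC)cc1 | intermediate
24 | 1,3-dioxoisoindolin-2-yl ester of 23 (N-acyloxyphthalimide) | I/C=C(\C)[C@H](/C=C/[C@@](C)(CC=C)C/C=C(\CCC(=O)ON1C(=O)c2ccccc2C1=O)C(=O)OCC)OCc1ccc(OC)cc1 | intermediate (not isolated)
25 | ethyl (1E,4S,5E,7S,8E)-7-[(4-methoxybenzyl)oxy]-4,8-dimethyl-4-(prop-2-en-1-yl)cycloundeca-1,5,8-triene-1-carboxylate | COc1ccc(CO[C@H]2/C=C/[C@@](C)(CC=C)C/C=C(/C(=O)OCC)CC/C=C2\C)cc1 | intermediate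
26 | [(1E,4S,5E,7S,8E)-7-[(4-methoxybenzyl)oxy]-4,8-dimethyl-4-(prop-2-en-1-yl)cycloundeca-1,5,8-trien-1-yl]methanol | COc1ccc(CO[C@H]2/C=C/[C@@](C)(CC=C)C/C=C(/CO)CC/C=C2\C)cc1 | intermediate
27 | tert-butyl{[(1E,4S,5E,7S,8E)-7-[(4-methoxybenzyl)oxy]-4,8-dimethyl-4-(prop-2-en-1-yl)cycloundeca-1,5,8-trien-1-yl]methoxy}dimethylsilane | COc1ccc(CO[C@H]2/C=C/[C@@](C)(CC=C)C/C=C(/CO[Si](C)(C)C(C)(C)C)CC/C=C2\C)cc1 | intermediate
28 | (1S,2E,6E,9S,10E)-6-{[(tert-butyldimethylsilyl)oxy]methyl}-2,9-dimethyl-9-(prop-2-en-1-yl)cycloundeca-2,6,10-trien-1-ol | O[C@H]1/C=C/[C@@](C)(CC=C)C/C=C(/CO[Si](C)(C)C(C)(C)C)CC/C=C1\C | intermediate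
29 | (1S,2S,3E,5S,7E,11S)-8-{[(tert-butyldimethylsilyl)oxy]methyl}-1,5-dimethyl-5-(prop-2-en-1-yl)-12-oxabicyclo[9.1.0]dodeca-3,7-dien-2-ol | O[C@H]1/C=C/[C@@](C)(CC=C)C/C=C(/CO[Si](C)(C)C(C)(C)C)CC[C@@H]2O[C@]21C | intermediate
30 | 3-methylbut-2-enoic acid (senecioic acid) | CC(C)=CC(=O)O | starting material
31 | (1R,2R,3E,5S,7E,11S)-8-{[(tert-butyldimethylsilyl)oxy]methyl}-1,5-dimethyl-5-(prop-2-en-1-yl)-12-oxabicyclo[9.1.0]dodeca-3,7-dien-2-yl 3-methylbut-2-enoate | CC(C)=CC(=O)O[C@@H]1/C=C/[C@@](C)(CC=C)C/C=C(/CO[Si](C)(C)C(C)(C)C)CC[C@@H]2O[C@]21C | intermediate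
32 | 2-methylbut-3-en-2-ol | C=CC(C)(C)O | starting material
33 | (1R,2R,3E,5S,7E,11S)-8-{[(tert-butyldimethylsilyl)oxy]methyl}-5-[(2E)-4-hydroxy-4-methylpent-2-en-1-yl]-1,5-dimethyl-12-oxabicyclo[9.1.0]dodeca-3,7-dien-2-yl 3-methylbut-2-enoate | CC(C)=CC(=O)O[C@@H]1/C=C/[C@@](C)(C/C=C/C(C)(C)O)C/C=C(/CO[Si](C)(C)C(C)(C)C)CC[C@@H]2O[C@]21C | intermediate
34 | (1R,2R,3E,5S,7E,11S)-8-(hydroxymethyl)-5-[(2E)-4-hydroxy-4-methylpent-2-en-1-yl]-1,5-dimethyl-12-oxabicyclo[9.1.0]dodeca-3,7-dien-2-yl 3-methylbut-2-enoate | CC(C)=CC(=O)O[C@@H]1/C=C/[C@@](C)(C/C=C/C(C)(C)O)C/C=C(/CO)CC[C@@H]2O[C@]21C | target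

**Step count**
Total: 19 steps. Longest linear sequence: 17 steps (steps 1–5, 7, 8, 10–19).

**Three steps most likely to fail**

Step 12 (the proposed new macrocyclisation). The tethered radical capture must outrun 1,5-hydrogen transfer from the allylic C6–H, reduction of the radical and oligomerisation. The fallback uses known chemistry and closes the ring at C7=C8 instead. It sets out from 17: reduction with i-Bu2AlH at −78 °C with isolation of aldehyde 21, then a Negishi coupling (Pd(OAc)2, SPhos, THF, rt) of its vinyl iodide with the organozinc reagent ethyl 2-(diethoxyphosphoryl)-4-(iodozincio)butanoate F1 (from the corresponding iodide, Zn, LiCl), which gives the phosphonate aldehyde ethyl (5E,7S,8E,10S)-2-(diethoxyphosphoryl)-7-[(4-methoxybenzyl)oxy]-6,10-dimethyl-12-oxo-10-(prop-2-en-1-yl)dodeca-5,8-dienoate F2. An intramolecular Horner–Wadsworth–Emmons olefination (LiCl, DBU, MeCN, 1 mM) then forms the ring, with ring strain expected to favour the isomer having C6 and C9 cis. The fallback comes back to the route at 25.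

Step 17 (Mitsunobu inversion). C2 is a hindered, allylic, epoxide-flanked carbinol and senecioic acid is a weak acid, so displacement may be slow and elimination or SN2′ may compete. The fallback sets out from 29: chloromethanesulfonyl chloride and pyridine give the isolable sulfonate (1R,2S,3E,5S,7E,11S)-8-{[(tert-butyldimethylsilyl)oxy]methyl}-1,5-dimethyl-5-(prop-2-en-1-yl)-12-oxabicyclo[9.1.0]dodeca-3,7-dien-2-yl chloromethanesulfonate F3. This is displaced with inversion by caesium 3-methylbut-2-enoate F4 (from 30 and Cs2CO3) with 18-crown-6 in toluene at 70 °C. The fallback comes back to the route at 31.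

Step 7 (chelation-controlled addition). Aldehyde 9 can epimerise or slip into conjugation, and the syn selectivity depends on clean chelation. The fallback sets out from 9 and 12: alkenyllithium 13 is added in THF at −78 °C without a chelating salt, which gives 15 mixed with its epimer (1E,3R,4S,5E)-1-iodo-3-[(4-methoxybenzyl)oxy]-2,6-dimethylnona-1,5,8-trien-4-ol F5. The mixture is oxidised with Dess–Martin periodinane to the enone (1E,3R,5E)-1-iodo-3-[(4-methoxybenzyl)oxy]-2,6-dimethylnona-1,5,8-trien-4-one F6. Felkin–Anh reduction with LiBH(s-Bu)3 in THF at −78 °C then sets the carbinol by hydride delivery anti to the C–O bond. The fallback comes back to the route at 15.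

**Further compounds**
F1 | step 12 | ethyl 2-(diethoxyphosphoryl)-4-(iodozincio)butanoate | CCOC(=O)C(CC[Zn]I)P(=O)(OCC)OCC
F2 | step 12 | ethyl (5E,7S,8E,10S)-2-(diethoxyphosphoryl)-7-[(4-methoxybenzyl)oxy]-6,10-dimethyl-12-oxo-10-(prop-2-en-1-yl)dodeca-5,8-dienoate | CCOC(=O)C(CC/C=C(\C)[C@H](/C=C/[C@@](C)(CC=C)CC=O)OCc1ccc(OC)cc1)P(=O)(OCC)OCC
F3 | step 17 | (1R,2S,3E,5S,7E,11S)-8-{[(tert-butyldimethylsilyl)oxy]methyl}-1,5-dimethyl-5-(prop-2-en-1-yl)-12-oxabicyclo[9.1.0]dodeca-3,7-dien-2-yl chloromethanesulfonate | ClCS(=O)(=O)O[C@H]1/C=C/[C@@](C)(CC=C)C/C=C(/CO[Si](C)(C)C(C)(C)C)CC[C@@H]2O[C@]21C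
F4 | step 17 | caesium 3-methylbut-2-enoate | [Cs+].[O-]C(=O)C=C(C)C
F5 | step 7 | (1E,3R,4S,5E)-1-iodo-3-[(4-methoxybenzyl)oxy]-2,6-dimethylnona-1,5,8-trien-4-ol | I/C=C(\C)[C@H]([C@@H](O)/C=C(\C)CC=C)OCc1ccc(OC)cc1
F6 | step 7 | (1E,3R,5E)-1-iodo-3-[(4-methoxybenzyl)oxy]-2,6-dimethylnona-1,5,8-trien-4-one | I/C=C(\C)[C@H](C(=O)/C=C(\C)CC=C)OCc1ccc(OC)cc1
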